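Labdane numbering is used throughout: ring A = C1–C5 and C10, ring B = C5–C10, C20 = the methyl on C10, C11–C16 = side chain, butenolide on C15. β is the face of the C10 methyl.
Cuts: C15–C16 (vinylogous aldol to the butenolide), C13=C14 (olefination), C9–C11 (addition to a C9 ketone), C8–OH and C8–CH3 (enolate chemistry), ring A at C1–C10 and C2–C3 (one annulation, C1–C2 from a vinylphosphonium salt), C4–C5 (Claisen), C10–C20 (Baylis–Hillman).
Forward: ring B is (S)-4-silyloxycyclohexenone; Baylis–Hillman and Claisen steps give the C10 exo-methylene and the C4(CH3)2–C3HO arm; the key step closes ring A and creates quaternary C10; the C9 ketone then serves to build C8 and attach C11–C13/C16; C14–C15 and the preformed butenolide ring come last.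
Enabling feature: C1 and C2 are bare methylenes between quaternary C10 and C3; C3 sits next to the gem-dimethyl C4 and can therefore be a non-enolisable aldehyde; C10 is α to C9, where a temporary ketone (later the side-chain carbon, oxygen removed in step 10) makes C10 an enolate carbon.
Stereochemistry: C6 (from the starting enone) directs C5 (Claisen anti to the silyloxy group); C5 directs C10 (anti Michael addition); the 10β-methyl directs C8 (α-face hydroxylation) and, with the 8β-methyl, C9 (α-face hydrogen transfer); C15/C16 come from a BINOL–titanium-controlled syn vinylogous aldol; the C13 alkene from an E-selective olefination.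
Key step: step 4

Remark: (S)-4-[(tert-butyldimethylsilyl)oxy]cyclohex-2-en-1-one (1) is assumed to be a purchasable enantiopure building block; all other inputs are catalogue reagents.

Step 1
Reactants: 1 (S)-4-[(tert-butyldimethylsilyl)oxy]cyclohex-2-en-1-one
Product: 2 (S)-4-[(tert-butyldimethylsilyl)oxy]-2-(hydroxymethyl)cyclohex-2-en-1-one
Conditions: aq. CH2O (37 %), 4-(dimethylamino)pyridine (cat.), THF, rt
Reagents that add atoms: formaldehyde (C=O)
Why: Morita–Baylis–Hillman reaction: the amine adds reversibly to the enone β-carbon (C5), the enolate is hydroxymethylated at the α-carbon (C10) and the amine is expelled, which installs C20 as the allylic CH2OH needed for the sigmatropic step; no stereocentre is formed and C6 is untouched.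

Step 2
Reactants: 2 (S)-4-[(tert-butyldimethylsilyl)oxy]-2-(hydroxymethyl)cyclohex-2-en-1-one
Product: 3 (S)-4-[(tert-butyldimethylsilyl)oxy]-2-{[(2-methylprop-2-en-1-yl)oxy]methyl}cyclohex-2-en-1-one
Conditions: Ag2O, 3-bromo-2-methylprop-1-ene, CH2Cl2, 4 Å molecular sieves, rt, dark
Reagents that add atoms: 3-bromo-2-methylprop-1-ene (C=C(C)CBr)
Why: Silver-oxide-mediated Williamson-type O-alkylation, chosen because it avoids an alkoxide base that would open retro-aldol and elimination pathways in the hydroxymethyl enone.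

Step 3
Reactants: 3 (S)-4-[(tert-butyldimethylsilyl)oxy]-2-{[(2-methylprop-2-en-1-yl)oxy]methyl}cyclohex-2-en-1-one
Product: 5 2-[(1S,2S)-2-[(tert-butyldimethylsilyl)oxy]-6-methylidene-5-oxocyclohexyl]-2-methylpropanal, via isobutenyl ether 4 (not isolated)
Conditions: [IrCl(coe)2]2 (1 mol %), PCy3, NaBPh4, CH2Cl2/acetone, rt; then PPh3, ClCH2CH2Cl, 80 °C
Reagents that add atoms: none
Why: Isomerisation–Claisen rearrangement: an iridium hydride moves the terminal 1,1-disubstituted double bond of the methallyl ether into conjugation with oxygen (4), and the allyl vinyl ether then undergoes a [3,3]-sigmatropic shift that forms the C4–C5 bond with its quaternary C4, the C3 aldehyde and the C10 exocyclic methylene at once; C5 is set by bond formation on the ring face opposite the pseudoaxial C6 silyloxy group (5,6-trans), the same bias that governs conjugate additions to 4-silyloxycyclohexenones.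

Step 4
Reactants: 5 2-[(1S,2S)-2-[(tert-butyldimethylsilyl)oxy]-6-methylidene-5-oxocyclohexyl]-2-methylpropanal; 6 ethenyl(triphenyl)phosphonium bromide (vinyltriphenylphosphonium bromide)
Product: 9 (4S,4aS,8aS)-4-[(tert-butyldimethylsilyl)oxy]-5,5,8a-trimethyl-3,4,4a,5,8,8a-hexahydronaphthalen-1(2H)-one (trans-fused ring A/ring B ketone with the C2=C3 alkene), via tributyltin enolate 7 (not isolated), via phosphonium ylide 8 (not isolated)
Conditions: Bu3SnH (1.1 equiv), Pd(PPh3)4 (3 mol %), THF, 0 °C to rt; then 6 (1.3 equiv), DMF, rt to 60 °C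
Reagents that add atoms: none
Why: Proposed new method: 1,4-hydrostannation of the exocyclic enone of 5, catalysed by zerovalent palladium, should give the regiodefined tributyltin enolate 7 without touching the hindered aldehyde; bromide from the added salt 6 coordinates tin, the resulting stannate enolate adds through C10 to the vinylphosphonium ion (bond C10–C1), and the non-stabilised ylide 8 closes by intramolecular Wittig reaction on the C3 aldehyde (bond C2=C3). The closest known reaction types are the enolate/vinylphosphonium Michael–intramolecular Wittig cycloalkene annulation and the Michael additions of halide-activated tin enolates made by conjugate hydrostannation of enones; their union in one flask, with the enolate generated reductively beside a free aldehyde, is the new element. Ring A is closed as a cyclohexene by 6-exo-trig attack of the ylide carbon C2 on the C3 carbonyl and collapse of the oxaphosphetane, which can only give the cis ring alkene. The one new stereocentre, quaternary C10, is set in the Michael step: the planar enolate is attacked on the face opposite the vicinal C5 substituent (the CMe2CHO group, pseudoaxial through A(1,2) strain with the C10 methyl), so C1 ends trans to C4 and the ring fusion is trans (10β-methyl, 5α-H). The step needs hydride delivery to the enone and not to the aldehyde (secured by the palladium/tin hydride couple and the α-quaternary, non-enolisable aldehyde), C- rather than O-alkylation at a tetrasubstituted enolate carbon (soft stannyl enolate, slim cationic acceptor), and Wittig closure on the aldehyde and not on the C9 ketone (six- against four-membered ring).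

Step 5
Reactants: 9 (4S,4aS,8aS)-4-[(tert-butyldimethylsilyl)oxy]-5,5,8a-trimethyl-3,4,4a,5,8,8a-hexahydronaphthalen-1(2H)-one
Product: 10 (4S,4aS,8aS)-4-[(tert-butyldimethylsilyl)oxy]-5,5,8a-trimethyloctahydronaphthalen-1(2H)-one
Conditions: H2 (1 atm), Pd/C, EtOAc, rt
Reagents that add atoms: none
Why: Heterogeneous catalytic hydrogenation of the cis-disubstituted ring-A alkene left by the Wittig closure; the ketone and silyl ether are inert and no stereocentre is created.

Step 6
Reactants: 10 (4S,4aS,8aS)-4-[(tert-butyldimethylsilyl)oxy]-5,5,8a-trimethyloctahydronaphthalen-1(2H)-one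
Product: 11 (2R,4S,4aS,8aS)-4-[(tert-butyldimethylsilyl)oxy]-2,5,5,8a-tetramethyloctahydronaphthalen-1(2H)-one (8α-methyl ketone)
Conditions: LiN(iPr)2, THF, −78 °C; MeI, −78 to −20 °C
Reagents that add atoms: iodomethane (CI)
Why: Kinetic enolate alkylation: the C9 ketone can enolise only towards C8 because C10 is quaternary, and iodomethane should enter from the α face opposite the axial C10 methyl (this centre is re-formed in step 7, so its configuration is immaterial).

Step 7
Reactants: 11 (2R,4S,4aS,8aS)-4-[(tert-butyldimethylsilyl)oxy]-2,5,5,8a-tetramethyloctahydronaphthalen-1(2H)-one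
Product: 12 (2R,4S,4aS,8aS)-4-[(tert-butyldimethylsilyl)oxy]-2-hydroxy-2,5,5,8a-tetramethyloctahydronaphthalen-1(2H)-one (8α-hydroxy-8β-methyl ketone)
Conditions: KN(SiMe3)2, THF, −78 to −40 °C; 2-(benzenesulfonyl)-3-phenyloxaziridine, −78 °C; AcOH
Reagents that add atoms: 2-(benzenesulfonyl)-3-phenyloxaziridine (O=S(=O)(N1OC1c1ccccc1)c1ccccc1)
Why: Electrophilic α-hydroxylation of the tetrasubstituted potassium enolate with an N-sulfonyloxaziridine (Davis oxidation); the oxidant should approach C8 from the α face because the β face is screened by the 1,3-related axial C10 methyl, which gives the 8α-hydroxy-8β-methyl centre.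

Step 8
Reactants: 12 (2R,4S,4aS,8aS)-4-[(tert-butyldimethylsilyl)oxy]-2-hydroxy-2,5,5,8a-tetramethyloctahydronaphthalen-1(2H)-one
Product: 13 (2R,4S,4aS,8aS)-4-[(tert-butyldimethylsilyl)oxy]-2,5,5,8a-tetramethyl-2-[(triethylsilyl)oxy]octahydronaphthalen-1(2H)-one
Conditions: Et3SiOTf, 2,6-lutidine, CH2Cl2, 0 °C
Reagents that add atoms: triethylsilyl trifluoromethanesulfonate (CC[Si](CC)(CC)OS(=O)(=O)C(F)(F)F)
Why: Silylation of the hindered tertiary alcohol with a silyl triflate and a hindered pyridine base protects O8 for the organometallic and radical steps and prevents diol chemistry at C8/C9.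

Step 9
Reactants: 13 (2R,4S,4aS,8aS)-4-[(tert-butyldimethylsilyl)oxy]-2,5,5,8a-tetramethyl-2-[(triethylsilyl)oxy]octahydronaphthalen-1(2H)-one; 14 2-(2-bromoethyl)-2-methyl-1,3-dioxolane
Product: 16 methyl oxalate of the C9 tertiary carbinol (C9 carries the 2-(2-methyl-1,3-dioxolan-2-yl)ethyl chain on the α face and the methoxyoxalyloxy group on the β face; 6α-OTBS and 8α-OTES unchanged), via bromomagnesium alkoxide 15 (not isolated)
Conditions: 14, Mg, THF (Grignard reagent); 13, LaCl3·2LiCl, THF, 0 °C to rt; then ClC(O)CO2Me, −40 to 0 °C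
Reagents that add atoms: methyl chlorooxoacetate (COC(=O)C(Cl)=O)
Why: Lanthanum-chloride-promoted Grignard 1,2-addition to a ketone that cannot enolise (both α-carbons quaternary), the nucleophile entering from the α face away from the axial C8 and C10 methyls, followed by O-acylation of the covalent magnesium alkoxide 15 before silyl migration can compete; this forms the C9–C11 bond and arms the superfluous C9 oxygen as a tertiary methyl oxalate.

Step 10
Reactants: 16 methyl oxalate of the C9 tertiary carbinol
Product: 17 6α-[(tert-butyldimethylsilyl)oxy]-8α-[(triethylsilyl)oxy]-14,15-dinorlabdan-13-one ethylene ketal (9α-H with the side chain β)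
Conditions: Bu3SnH, AIBN (cat.), toluene, 110 °C
Reagents that add atoms: none
Why: Tin-hydride radical deoxygenation of a tertiary methyl oxalate (Barton–McCombie type): fragmentation gives the tertiary C9 radical, which should abstract hydrogen from Bu3SnH on the α face, opposite the two flanking axial methyls at C8 and C10, so that H-9 is α and the side chain equatorial (β); the oxygen of the temporary C9 ketone is thereby removed.

Step 11
Reactants: 17 6α-[(tert-butyldimethylsilyl)oxy]-8α-[(triethylsilyl)oxy]-14,15-dinorlabdan-13-one ethylene ketal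
Product: 18 6α-[(tert-butyldimethylsilyl)oxy]-8α-[(triethylsilyl)oxy]-14,15-dinorlabdan-13-one
Conditions: pyridinium p-toluenesulfonate (cat.), acetone–H2O, 40 °C
Reagents that add atoms: water (O)
Why: Acid-catalysed hydrolysis of the dioxolane under conditions mild enough to keep the tertiary triethylsilyl and the secondary tert-butyldimethylsilyl ether.

Step 12
Reactants: 18 6α-[(tert-butyldimethylsilyl)oxy]-8α-[(triethylsilyl)oxy]-14,15-dinorlabdan-13-one
Product: 19 ethyl (13E)-6α-[(tert-butyldimethylsilyl)oxy]-8α-[(triethylsilyl)oxy]labd-13-en-15-oate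
Conditions: (EtO)2P(O)CH2CO2Et, NaH, THF, 0 °C to reflux; chromatographic removal of the Z isomer
Reagents that add atoms: triethyl phosphonoacetate (CCOC(=O)CP(=O)(OCC)OCC)
Why: Horner–Wadsworth–Emmons olefination of the methyl ketone; the stabilised phosphonate anion should favour the E trisubstituted enoate (ester trans to the C12 methylene).

Step 13
Reactants: 19 ethyl (13E)-6α-[(tert-butyldimethylsilyl)oxy]-8α-[(triethylsilyl)oxy]labd-13-en-15-oate
Product: 20 (13E)-6α-[(tert-butyldimethylsilyl)oxy]-8α-[(triethylsilyl)oxy]labd-13-en-15-ol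
Conditions: iBu2AlH (2.2 equiv), CH2Cl2, −78 °C; aqueous work-up
Reagents that add atoms: none
Why: 1,2-Reduction of the conjugated ester to the allylic alcohol by an aluminium hydride at low temperature, with retention of the alkene geometry.

Step 14
Reactants: 20 (13E)-6α-[(tert-butyldimethylsilyl)oxy]-8α-[(triethylsilyl)oxy]labd-13-en-15-ol
Product: 21 (13E)-6α-[(tert-butyldimethylsilyl)oxy]-8α-[(triethylsilyl)oxy]labd-13-en-15-al
Conditions: MnO2, CH2Cl2, rt
Reagents that add atoms: none
Why: Selective oxidation of the allylic alcohol with activated manganese dioxide, which leaves the E geometry intact.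

Step 15
Reactants: 22 4-methylfuran-2(5H)-one
Product: 23 4-methyl-2-[(trimethylsilyl)oxy]furan
Conditions: Me3SiOTf, Et3N, CH2Cl2, 0 °C
Reagents that add atoms: trimethylsilyl trifluoromethanesulfonate (C[Si](C)(C)OS(=O)(=O)C(F)(F)F)
Why: Soft enolisation and O-silylation of the butenolide to the aromatic 2-silyloxyfuran, the γ-nucleophile for the vinylogous aldol reaction.

Step 16
Reactants: 21 (13E)-6α-[(tert-butyldimethylsilyl)oxy]-8α-[(triethylsilyl)oxy]labd-13-en-15-al; 23 4-methyl-2-[(trimethylsilyl)oxy]furan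
Product: 25 6-O-tert-butyldimethylsilyl-8-O-triethylsilyl ether of the target (free 15S carbinol next to the 16S butenolide), via trimethylsilyl ether 24 (not isolated)
Conditions: Ti(OiPr)4 (20 mol %), (R)-BINOL (20 mol %), THF/Et2O, −20 °C; then aq. citric acid
Reagents that add atoms: none
Why: Catalytic asymmetric vinylogous Mukaiyama aldol reaction: the furan attacks the aldehyde 1,2 through its C5 (γ) position to form the C15–C16 bond; an open antiperiplanar transition state should give the syn (threo) C15/C16 pair, and the chiral titanium–BINOLate selects the aldehyde face, (R)-BINOL being the antipode expected to lead to 15S,16S, with the decalin stereocentres too remote to interfere; mild acid cleaves the O15 trimethylsilyl ether of 24.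

Step 17
Reactants: 25 6-O-tert-butyldimethylsilyl-8-O-triethylsilyl ether of the target
Product: 26 (5S)-5-{(1S,2E)-5-[(1R,2R,4S,4aS,8aS)-2,4-dihydroxy-2,5,5,8a-tetramethyldecahydronaphthalen-1-yl]-1-hydroxy-3-methylpent-2-en-1-yl}-4-methylfuran-2(5H)-one
Conditions: HF·pyridine, pyridine, THF, 0 °C to rt
Reagents that add atoms: none
Why: Fluoride-mediated cleavage of both silyl ethers with buffered hydrogen fluoride–pyridine, chosen because the butenolide γ-stereocentre and the allylic carbinol would not tolerate basic fluoride or strong acid.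

Compound list
1 | (S)-4-[(tert-butyldimethylsilyl)oxy]cyclohex-2-en-1-one | O=C1C=C[C@@H](O[Si](C)(C)C(C)(C)C)CC1 | starting material
2 | (S)-4-[(tert-butyldimethylsilyl)oxy]-2-(hydroxymethyl)cyclohex-2-en-1-one | O=C1C(CO)=C[C@@H](O[Si](C)(C)C(C)(C)C)CC1 | intermediate
3 | (S)-4-[(tert-butyldimethylsilyl)oxy]-2-{[(2-methylprop-2-en-1-yl)oxy]methyl}cyclohex-2-en-1-one | O=C1C(COCC(C)=C)=C[C@@H](O[Si](C)(C)C(C)(C)C)CC1 | intermediate
4 | (S)-4-[(tert-butyldimethylsilyl)oxy]-2-{[(2-methylprop-1-en-1-yl)oxy]methyl}cyclohex-2-en-1-one (isobutenyl ether) | O=C1C(COC=C(C)C)=C[C@@H](O[Si](C)(C)C(C)(C)C)CC1 | intermediate (not isolated)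
5 | 2-[(1S,2S)-2-[(tert-butyldimethylsilyl)oxy]-6-methylidene-5-oxocyclohexyl]-2-methylpropanal | O=CC(C)(C)[C@@H]1[C@@H](O[Si](C)(C)C(C)(C)C)CCC(=O)C1=C | intermediate
6 | ethenyl(triphenyl)phosphonium bromide | C=C[P+](c1ccccc1)(c1ccccc1)c1ccccc1.[Br-] | starting material
7 | tributyltin enolate of 5 (C9–O–SnBu3, tetrasubstituted C9=C10 bearing the new C20 methyl; C5 and C6 as in 5) | O=CC(C)(C)[C@@H]1[C@@H](O[Si](C)(C)C(C)(C)C)CCC(O[Sn](CCCC)(CCCC)CCCC)=C1C | intermediate (not isolated)
8 | phosphonium ylide from 7 and 6 (quaternary C10 with β-methyl and α-CH2CH=PPh3; C9 ketone and C3 aldehyde free) | O=CC(C)(C)[C@@H]1[C@@H](O[Si](C)(C)C(C)(C)C)CCC(=O)[C@@]1(C)CC=P(c1ccccc1)(c1ccccc1)c1ccccc1 | intermediate (not isolated)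
9 | (4S,4aS,8aS)-4-[(tert-butyldimethylsilyl)oxy]-5,5,8a-trimethyl-3,4,4a,5,8,8a-hexahydronaphthalen-1(2H)-one | O=C1[C@@]2(C)CC=CC(C)(C)[C@@H]2[C@@H](O[Si](C)(C)C(C)(C)C)CC1 | intermediate
10 | (4S,4aS,8aS)-4-[(tert-butyldimethylsilyl)oxy]-5,5,8a-trimethyloctahydronaphthalen-1(2H)-one | O=C1[C@@]2(C)CCCC(C)(C)[C@@H]2[C@@H](O[Si](C)(C)C(C)(C)C)CC1 | intermediate
11 | (2R,4S,4aS,8aS)-4-[(tert-butyldimethylsilyl)oxy]-2,5,5,8a-tetramethyloctahydronaphthalen-1(2H)-one | O=C1[C@@]2(C)CCCC(C)(C)[C@@H]2[C@@H](O[Si](C)(C)C(C)(C)C)C[C@H]1C | intermediate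
12 | (2R,4S,4aS,8aS)-4-[(tert-butyldimethylsilyl)oxy]-2-hydroxy-2,5,5,8a-tetramethyloctahydronaphthalen-1(2H)-one | O=C1[C@@]2(C)CCCC(C)(C)[C@@H]2[C@@H](O[Si](C)(C)C(C)(C)C)C[C@@]1(C)O | intermediate
13 | (2R,4S,4aS,8aS)-4-[(tert-butyldimethylsilyl)oxy]-2,5,5,8a-tetramethyl-2-[(triethylsilyl)oxy]octahydronaphthalen-1(2H)-one | O=C1[C@@]2(C)CCCC(C)(C)[C@@H]2[C@@H](O[Si](C)(C)C(C)(C)C)C[C@@]1(C)O[Si](CC)(CC)CC | intermediate
14 | 2-(2-bromoethyl)-2-methyl-1,3-dioxolane | CC1(CCBr)OCCO1 | starting material
15 | bromomagnesium alkoxide of the C9 adduct (chain α, O–MgBr β at C9) | CC1(CC[C@@]2(O[Mg]Br)[C@@]3(C)CCCC(C)(C)[C@@H]3[C@@H](O[Si](C)(C)C(C)(C)C)C[C@@]2(C)O[Si](CC)(CC)CC)OCCO1 | intermediate (not isolated)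
16 | methyl oxalate of the C9 tertiary carbinol (chain α, methoxyoxalyloxy β at C9) | CC1(CC[C@@]2(OC(=O)C(=O)OC)[C@@]3(C)CCCC(C)(C)[C@@H]3[C@@H](O[Si](C)(C)C(C)(C)C)C[C@@]2(C)O[Si](CC)(CC)CC)OCCO1 | intermediate
17 | 6α-[(tert-butyldimethylsilyl)oxy]-8α-[(triethylsilyl)oxy]-14,15-dinorlabdan-13-one ethylene ketal | CC1(CC[C@@H]2[C@@]3(C)CCCC(C)(C)[C@@H]3[C@@H](O[Si](C)(C)C(C)(C)C)C[C@@]2(C)O[Si](CC)(CC)CC)OCCO1 | intermediate
18 | 6α-[(tert-butyldimethylsilyl)oxy]-8α-[(triethylsilyl)oxy]-14,15-dinorlabdan-13-one | CC(=O)CC[C@@H]1[C@@]2(C)CCCC(C)(C)[C@@H]2[C@@H](O[Si](C)(C)C(C)(C)C)C[C@@]1(C)O[Si](CC)(CC)CC | intermediate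
19 | ethyl (13E)-6α-[(tert-butyldimethylsilyl)oxy]-8α-[(triethylsilyl)oxy]labd-13-en-15-oate | CCOC(=O)/C=C(\C)CC[C@@H]1[C@@]2(C)CCCC(C)(C)[C@@H]2[C@@H](O[Si](C)(C)C(C)(C)C)C[C@@]1(C)O[Si](CC)(CC)CC | intermediate
20 | (13E)-6α-[(tert-butyldimethylsilyl)oxy]-8α-[(triethylsilyl)oxy]labd-13-en-15-ol | OC/C=C(\C)CC[C@@H]1[C@@]2(C)CCCC(C)(C)[C@@H]2[C@@H](O[Si](C)(C)C(C)(C)C)C[C@@]1(C)O[Si](CC)(CC)CC | intermediate
21 | (13E)-6α-[(tert-butyldimethylsilyl)oxy]-8α-[(triethylsilyl)oxy]labd-13-en-15-al | O=C/C=C(\C)CC[C@@H]1[C@@]2(C)CCCC(C)(C)[C@@H]2[C@@H](O[Si](C)(C)C(C)(C)C)C[C@@]1(C)O[Si](CC)(CC)CC | intermediate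
22 | 4-methylfuran-2(5H)-one | CC1=CC(=O)OC1 | starting material
23 | 4-methyl-2-[(trimethylsilyl)oxy]furan | Cc1coc(O[Si](C)(C)C)c1 | intermediate
24 | 15-O-trimethylsilyl, 6-O-tert-butyldimethylsilyl, 8-O-triethylsilyl ether of the target | CC1=CC(=O)O[C@@H]1[C@@H](O[Si](C)(C)C)/C=C(\C)CC[C@@H]1[C@@]2(C)CCCC(C)(C)[C@@H]2[C@@H](O[Si](C)(C)C(C)(C)C)C[C@@]1(C)O[Si](CC)(CC)CC | intermediate (not isolated)
25 | 6-O-tert-butyldimethylsilyl, 8-O-triethylsilyl ether of the target | CC1=CC(=O)O[C@@H]1[C@@H](O)/C=C(\C)CC[C@@H]1[C@@]2(C)CCCC(C)(C)[C@@H]2[C@@H](O[Si](C)(C)C(C)(C)C)C[C@@]1(C)O[Si](CC)(CC)CC | intermediate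
26 | (5S)-5-{(1S,2E)-5-[(1R,2R,4S,4aS,8aS)-2,4-dihydroxy-2,5,5,8a-tetramethyldecahydronaphthalen-1-yl]-1-hydroxy-3-methylpent-2-en-1-yl}-4-methylfuran-2(5H)-one | CC1=CC(=O)O[C@@H]1[C@@H](O)/C=C(\C)CC[C@@H]1[C@@]2(C)CCCC(C)(C)[C@@H]2[C@@H](O)C[C@@]1(C)O | target

Total step count: 17. Longest linear sequence: 16 steps (steps 1–14, 16 and 17; step 15 makes the silyloxyfuran).

Steps most likely to fail

Step 4 (proposed new method). The tin enolate may be protonated or O-alkylated instead of adding through the congested C10. The aldehyde may be reduced or may undergo intermolecular Wittig reaction. Facial selectivity at C10 may be poor. The fallback uses known reaction types and sets out from 5. Wittig methylenation of the aldehyde (Ph3P=CH2, THF, −78 °C) should give the diene ketone (3S,4S)-4-[(tert-butyldimethylsilyl)oxy]-2-methylidene-3-(2-methylbut-3-en-2-yl)cyclohexan-1-one F1. Conjugate reduction with K[s-Bu3BH] and trapping of the potassium enolate with allyl bromide, trans to the C5 group, should give the 2-allyl-2-methyl ketone F2. Ring-closing metathesis with second-generation Grubbs catalyst then closes ring A and returns to 9.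

Step 9. Addition to the C9 ketone, which is flanked by two quaternary carbons, may stall, and reduction or silyl migration may take over before the alkoxide is acylated. The fallback sets out from 13 and changes the nucleophile to a sterically slim acetylide. The lithium acetylide of 2-ethynyl-2-methyl-1,3-dioxolane (n-BuLi, THF) is added and the alkoxide acylated in situ with methyl chlorooxoacetate to give the propargylic methyl oxalate F3. Radical deoxygenation (Bu3SnH, AIBN) should give the 9β-alkynyl compound F4; any allene isomer converges in the next operation. Hydrogenation (H2, Pd/C), which adds hydrogen to C9 from the α face where needed, returns to 17.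

Step 3. Isomerisation of the hindered 1,1-disubstituted allyl ether may be slow. The iridium hydride may move the exocyclic methylene of 5 into the ring. The congested [3,3] shift may show poor facial selectivity at C5.

Further compounds
F1 | step 4 | (3S,4S)-4-[(tert-butyldimethylsilyl)oxy]-2-methylidene-3-(2-methylbut-3-en-2-yl)cyclohexan-1-one | C=CC(C)(C)[C@@H]1[C@@H](O[Si](C)(C)C(C)(C)C)CCC(=O)C1=C
F2 | step 4 | (2S,3S,4S)-4-[(tert-butyldimethylsilyl)oxy]-2-methyl-3-(2-methylbut-3-en-2-yl)-2-(prop-2-en-1-yl)cyclohexan-1-one | C=CC(C)(C)[C@@H]1[C@@H](O[Si](C)(C)C(C)(C)C)CCC(=O)[C@@]1(C)CC=C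
F3 | step 9 | propargylic methyl oxalate (C9 carries the (2-methyl-1,3-dioxolan-2-yl)ethynyl group on the α face and the methoxyoxalyloxy group on the β face; 6α-OTBS and 8α-OTES as in 13) | CC1(C#C[C@@]2(OC(=O)C(=O)OC)[C@@]3(C)CCCC(C)(C)[C@@H]3[C@@H](O[Si](C)(C)C(C)(C)C)C[C@@]2(C)O[Si](CC)(CC)CC)OCCO1
F4 | step 9 | 11,12-didehydro analogue of 17 (9α-H with the β-alkynyl side chain) | CC1(C#C[C@@H]2[C@@]3(C)CCCC(C)(C)[C@@H]3[C@@H](O[Si](C)(C)C(C)(C)C)C[C@@]2(C)O[Si](CC)(CC)CC)OCCO1
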